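**Strategy.** Ring A of the isocoumarin is a resorcylate: the lactone carbonyl C1 sits on C8a, oxygens sit on C8 and C6, and C4a carries the carbon branch. The route therefore builds ring A last, onto the oxygen of the pentasubstituted ring B phenol, by closing the C4a–C8a bond of an eight-carbon 3,5,7-tricarbonyl chain whose C8 oxygen is already an aryl enol ether. One base-mediated aldol condensation and aromatisation creates ring A and, with it, the crowded diaryl ether without any C–O coupling. A tert-butyl ester on the chain shuts off acyl-substitution side paths, and benzyl groups on all other oxygens allow a single final hydrogenolysis.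

Key step: step 9

Assumption: tert-butyl but-2-ynoate and the two N-methoxy-N-methylamides are taken as purchasable, and the key-step precursor is drawn as its triketo tautomer although it should exist largely as a diketone enol.

Chain carbons are named by their later isocoumarin positions (C1 ester carbon, C8a its α-carbon, C8 enol-ether carbon, C7, C6, C5, C4a, C4).

**Step 1**
Reactants: 1 olivetol (5-pentylbenzene-1,3-diol)
Product: 2 1,3-bis(benzyloxy)-5-pentylbenzene
Conditions: BnBr (2.3 equiv), K2CO3 (3 equiv), DMF, rt to 50 °C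
Reagents that add atoms: benzyl bromide, BrCc1ccccc1
Why: Williamson ether synthesis: both phenoxides are benzylated by SN2 displacement, and carbonate in a dipolar aprotic solvent favours O- over C-alkylation of the resorcinol.

**Step 2**
Reactants: 2 1,3-bis(benzyloxy)-5-pentylbenzene
Product: 3 1,5-bis(benzyloxy)-2,4-dibromo-3-pentylbenzene
Conditions: NBS (2.05 equiv), MeCN, 0 °C to rt, dark
Reagents that add atoms: N-bromosuccinimide, BrN1C(=O)CCC1=O
Why: Electrophilic aromatic bromination: each bromine should enter ortho to one benzyloxy group and para to the other, which are the two equivalent positions flanking the pentyl chain, whereas the position between the two benzyloxy groups is shielded on both sides and stays free.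

**Step 3**
Reactants: 3 1,5-bis(benzyloxy)-2,4-dibromo-3-pentylbenzene
Product: 4 4,6-bis(benzyloxy)-3-bromo-2-pentylbenzoic acid
Conditions: n-BuLi (1.0 equiv), THF, −78 °C; CO2 (g), −78 °C to rt; aq. HCl
Reagents that add atoms: carbon dioxide, O=C=O
Why: Bromine–lithium exchange and carboxylation: the two bromines of 3 are related by the mirror plane through the pentyl-bearing carbon, so one equivalent of n-BuLi should give a single aryllithium, which is too electron-rich to exchange a second time and is trapped by CO2.

**Step 4**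
Reactants: 4 4,6-bis(benzyloxy)-3-bromo-2-pentylbenzoic acid
Product: 6 4,6-bis(benzyloxy)-3-hydroxy-2-pentylbenzoic acid, via dimethyl arylboronate 5 (not isolated)
Conditions: n-BuLi (2.1 equiv), THF, −78 °C; B(OMe)3 (3 equiv), −78 to 0 °C; 30% H2O2, aq. NaOH, 0 °C; then aq. HCl
Reagents that add atoms: trimethyl borate, COB(OC)OC (boron and methoxy groups of 5); hydrogen peroxide, OO (phenolic oxygen of 6)
Why: Bromine–lithium exchange on the lithium carboxylate, borylation and oxidation of the aryl boronate with 1,2-shift of the aryl group to oxygen: the first equivalent of n-BuLi only deprotonates the acid, the hindered carboxylate is inert to addition at −78 °C, and exchange is far faster than lateral deprotonation of the pentyl chain.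

**Step 5**
Reactants: 6 4,6-bis(benzyloxy)-3-hydroxy-2-pentylbenzoic acid
Product: 7 benzyl 4,6-bis(benzyloxy)-3-hydroxy-2-pentylbenzoate (ring B phenol)
Conditions: BnBr (1.05 equiv), KHCO3 (1.2 equiv), DMF, rt
Reagents that add atoms: benzyl bromide, BrCc1ccccc1
Why: Carboxylate O-alkylation (SN2): hydrogencarbonate ionises only the carboxylic acid, so the hindered phenol stays free, and alkylation on the carboxylate oxygen is not slowed by the two ortho substituents of the acid.

**Step 6**
Reactants: 7 benzyl 4,6-bis(benzyloxy)-3-hydroxy-2-pentylbenzoate; 8 tert-butyl but-2-ynoate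
Product: 9 benzyl 4,6-bis(benzyloxy)-3-{[(2E)-4-(tert-butoxy)-4-oxobut-2-en-2-yl]oxy}-2-pentylbenzoate
Conditions: K2CO3 (0.3 equiv), DMF, 80 °C
Reagents that add atoms: none
Why: Base-catalysed oxa-Michael addition of the phenoxide to the ynoate: the addition is reversible under the conditions and should settle on the more stable E enoate, in which the aryloxy group is trans to the ester and the methyl group (future C7) is cis to it.

**Step 7**
Reactants: 9 the E aryloxy-crotonate from step 6; 10 N-methoxy-N-methylacetamide
Product: 11 benzyl 4,6-bis(benzyloxy)-3-{[(2E)-1-(tert-butoxy)-1,5-dioxohex-2-en-3-yl]oxy}-2-pentylbenzoate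
Conditions: LiN(i-Pr)2 (1.1 equiv), THF, −78 °C; then 10 (1.3 equiv), −78 to −40 °C; cold 1 M HCl
Reagents that add atoms: none
Why: Vinylogous deprotonation and γ-acylation of a 3-oxy-crotonate dienolate: the methyl group cis to the ester is lithiated, the dienolate attacks the Weinreb amide through C7, and the chelated tetrahedral adduct holds until the acidic quench, so the acidic product never meets the dienolate; this adds C6 and C5.

**Step 8**
Reactants: 11 the 5-oxohexenoate from step 7; 10 N-methoxy-N-methylacetamide
Product: 12 benzyl 4,6-bis(benzyloxy)-3-{[(2E)-1-(tert-butoxy)-1,5,7-trioxooct-2-en-3-yl]oxy}-2-pentylbenzoate (key-step precursor)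
Conditions: LiN(i-Pr)2 (2.1 equiv), THF, −78 °C; then 10 (1.2 equiv), −78 to −30 °C; cold 1 M HCl
Reagents that add atoms: none
Why: Dianion chain extension of the acetoacetate-dianion type: the first equivalent of base removes the acidic C7 proton, the second a proton of the terminal methyl, the dianion is acylated at this terminal, least stabilised carbon (C5), and the ester, being part of the dienolate, is not electrophilic; this adds C4a and C4.

**Step 9 (key step)**
Reactants: 12 the 3-aryloxy-5,7-dioxooct-2-enoate from step 8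
Product: 14 benzyl 4,6-bis(benzyloxy)-3-[2-(tert-butoxycarbonyl)-5-hydroxy-3-methylphenoxy]-2-pentylbenzoate, via aldol adduct 13 (not isolated)
Conditions: Et3N (3 equiv), CH2Cl2, 0 °C to rt; aq. citric acid work-up
Reagents that add atoms: none
Why: Et3N reversibly removes a proton from C7 (the methylene between the enol-ether carbon C8 and the C6 ketone), and the resulting dienolate adds through its ester α-carbon C8a to the C4a methyl ketone to give aldol adduct 13, which loses water by E1cB elimination and tautomerises at C6 to the phenol. The closest known reaction type is the mild-base aldol aromatisation of 3,5,7-tricarbonyl esters and of their enol-ether-locked forms (6-(2,4-dioxoalkyl)-1,3-dioxin-4-ones) to resorcylates, here carried over to an acyclic aryl enol ether. Ring A closes in a 6-(enolexo)-exo-trig mode, forming only the C4a–C8a bond. The two stereocentres of 13 form without control and are both erased on aromatisation, so 14 has none. The step needs this closure to beat Dieckmann-type attack of C5 on the C1 ester, lactonisation of the C6 enol oxygen onto C1 and expulsion of the ring B aryloxide from C8. The tert-butyl ester makes both acyl substitutions at C1 slow, and a non-nucleophilic tertiary amine in an aprotic solvent offers no nucleophile that could displace the aryloxide from the vinylogous carbonate.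

**Step 10**
Reactants: 14 the ring A phenol from step 9
Product: 15 benzyl 4,6-bis(benzyloxy)-3-[5-(benzyloxy)-2-(tert-butoxycarbonyl)-3-methylphenoxy]-2-pentylbenzoate
Conditions: BnBr (1.2 equiv), K2CO3 (2 equiv), DMF, rt
Reagents that add atoms: benzyl bromide, BrCc1ccccc1
Why: Williamson ether synthesis on the only free phenol, which is acidic because it is para to the ester; the benzyl ether removes the acidic proton before the next, strongly basic step and is cleaved in the final hydrogenolysis.

**Step 11**
Reactants: 15 the ring A benzyl ether from step 10; 16 N-methoxy-N-methylhexanamide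
Product: 17 benzyl 4,6-bis(benzyloxy)-3-[5-(benzyloxy)-2-(tert-butoxycarbonyl)-3-(2-oxoheptyl)phenoxy]-2-pentylbenzoate
Conditions: LiN(i-Pr)2 (1.2 equiv), THF, −78 °C; then 16 (1.5 equiv), −78 to −20 °C; cold 1 M HCl
Reagents that add atoms: none
Why: Lateral lithiation of an ortho-toluate and acylation by a Weinreb amide: the ring A methyl is the only primary benzylic position ortho to an ester, whereas the benzylic methylene of ring B is secondary and wedged between the ester and the aryloxy group so that its anion cannot become coplanar with the ring, and the tetrahedral adduct prevents over-addition; this adds C3 and the pentyl chain.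

**Step 12**
Reactants: 17 the 2-oxoheptyl tert-butyl ester from step 11
Product: 19 benzyl 4,6-bis(benzyloxy)-3-{[6-(benzyloxy)-1-oxo-3-pentyl-1H-isochromen-8-yl]oxy}-2-pentylbenzoate, via keto acid 18 (not isolated)
Conditions: TFA/CH2Cl2 (1:4), 0 °C to rt
Reagents that add atoms: none
Why: Acidolysis of the tert-butyl ester and acid-catalysed cyclodehydration: the keto acid closes to the lactol and loses water to the conjugated 1H-isochromen-1-one, while the aryl benzyl ethers and the hindered benzyl ester are stable to TFA at room temperature.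

**Step 13**
Reactants: 19 the tetrabenzyl isocoumarin from step 12
Product: 20 4,6-dihydroxy-3-[(6-hydroxy-1-oxo-3-pentyl-1H-isochromen-8-yl)oxy]-2-pentylbenzoic acid (CNP0439913.0)
Conditions: H2 (1 atm), 10% Pd/C, EtOAc, rt
Reagents that add atoms: none
Why: Catalytic hydrogenolysis of three aryl benzyl ethers and one benzyl ester: the benzylic C–O bonds are cleaved under neutral conditions, which spare the decarboxylation-prone 2,4-dihydroxybenzoic acid, and the trisubstituted enol-lactone C3=C4 bond is reduced much more slowly, so the reaction is stopped after uptake of four equivalents of H2.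

**Compound list**

1 | olivetol (5-pentylbenzene-1,3-diol) | CCCCCc1cc(O)cc(O)c1 | starting material
2 | 1,3-bis(benzyloxy)-5-pentylbenzene | CCCCCc1cc(OCc2ccccc2)cc(OCc2ccccc2)c1 | intermediate
3 | 1,5-bis(benzyloxy)-2,4-dibromo-3-pentylbenzene | CCCCCc1c(Br)c(OCc2ccccc2)cc(OCc2ccccc2)c1Br | intermediate
4 | 4,6-bis(benzyloxy)-3-bromo-2-pentylbenzoic acid | CCCCCc1c(Br)c(OCc2ccccc2)cc(OCc2ccccc2)c1C(=O)O | intermediate
5 | dimethyl [4,6-bis(benzyloxy)-3-carboxy-2-pentylphenyl]boronate (present as its lithium salt) | CCCCCc1c(B(OC)OC)c(OCc2ccccc2)cc(OCc2ccccc2)c1C(=O)O | intermediate (not isolated)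
6 | 4,6-bis(benzyloxy)-3-hydroxy-2-pentylbenzoic acid | CCCCCc1c(O)c(OCc2ccccc2)cc(OCc2ccccc2)c1C(=O)O | intermediate
7 | benzyl 4,6-bis(benzyloxy)-3-hydroxy-2-pentylbenzoate | CCCCCc1c(O)c(OCc2ccccc2)cc(OCc2ccccc2)c1C(=O)OCc3ccccc3 | intermediate
8 | tert-butyl but-2-ynoate | CC#CC(=O)OC(C)(C)C | starting material
9 | benzyl 4,6-bis(benzyloxy)-3-{[(2E)-4-(tert-butoxy)-4-oxobut-2-en-2-yl]oxy}-2-pentylbenzoate | CC(C)(C)OC(=O)/C=C(\C)Oc1c(OCc2ccccc2)cc(OCc2ccccc2)c(C(=O)OCc2ccccc2)c1CCCCC | intermediate
10 | N-methoxy-N-methylacetamide | CC(=O)N(C)OC | starting material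
11 | benzyl 4,6-bis(benzyloxy)-3-{[(2E)-1-(tert-butoxy)-1,5-dioxohex-2-en-3-yl]oxy}-2-pentylbenzoate | CC(C)(C)OC(=O)/C=C(/Oc1c(OCc2ccccc2)cc(OCc2ccccc2)c(C(=O)OCc2ccccc2)c1CCCCC)CC(C)=O | intermediate
12 | benzyl 4,6-bis(benzyloxy)-3-{[(2E)-1-(tert-butoxy)-1,5,7-trioxooct-2-en-3-yl]oxy}-2-pentylbenzoate (triketo tautomer drawn) | CC(C)(C)OC(=O)/C=C(/Oc1c(OCc2ccccc2)cc(OCc2ccccc2)c(C(=O)OCc2ccccc2)c1CCCCC)CC(=O)CC(C)=O | intermediate (key-step precursor)
13 | benzyl 4,6-bis(benzyloxy)-3-{[6-(tert-butoxycarbonyl)-5-hydroxy-5-methyl-3-oxocyclohex-1-en-1-yl]oxy}-2-pentylbenzoate (mixture of diastereomers, racemic) | CC1(O)CC(=O)C=C(Oc2c(OCc3ccccc3)cc(OCc3ccccc3)c(C(=O)OCc3ccccc3)c2CCCCC)C1C(=O)OC(C)(C)C | intermediate (not isolated)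
14 | benzyl 4,6-bis(benzyloxy)-3-[2-(tert-butoxycarbonyl)-5-hydroxy-3-methylphenoxy]-2-pentylbenzoate | Cc1cc(O)cc(Oc2c(OCc3ccccc3)cc(OCc3ccccc3)c(C(=O)OCc3ccccc3)c2CCCCC)c1C(=O)OC(C)(C)C | intermediate (key-step product)
15 | benzyl 4,6-bis(benzyloxy)-3-[5-(benzyloxy)-2-(tert-butoxycarbonyl)-3-methylphenoxy]-2-pentylbenzoate | Cc1cc(OCc2ccccc2)cc(Oc2c(OCc3ccccc3)cc(OCc3ccccc3)c(C(=O)OCc3ccccc3)c2CCCCC)c1C(=O)OC(C)(C)C | intermediate
16 | N-methoxy-N-methylhexanamide | CCCCCC(=O)N(C)OC | starting material
17 | benzyl 4,6-bis(benzyloxy)-3-[5-(benzyloxy)-2-(tert-butoxycarbonyl)-3-(2-oxoheptyl)phenoxy]-2-pentylbenzoate | CCCCCC(=O)Cc1cc(OCc2ccccc2)cc(Oc2c(OCc3ccccc3)cc(OCc3ccccc3)c(C(=O)OCc3ccccc3)c2CCCCC)c1C(=O)OC(C)(C)C | intermediate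
18 | 4-(benzyloxy)-2-{4,6-bis(benzyloxy)-3-[(benzyloxy)carbonyl]-2-pentylphenoxy}-6-(2-oxoheptyl)benzoic acid | CCCCCC(=O)Cc1cc(OCc2ccccc2)cc(Oc2c(OCc3ccccc3)cc(OCc3ccccc3)c(C(=O)OCc3ccccc3)c2CCCCC)c1C(=O)O | intermediate (not isolated)
19 | benzyl 4,6-bis(benzyloxy)-3-{[6-(benzyloxy)-1-oxo-3-pentyl-1H-isochromen-8-yl]oxy}-2-pentylbenzoate | CCCCCc1cc2cc(OCc3ccccc3)cc(Oc3c(OCc4ccccc4)cc(OCc4ccccc4)c(C(=O)OCc4ccccc4)c3CCCCC)c2c(=O)o1 | intermediate
20 | 4,6-dihydroxy-3-[(6-hydroxy-1-oxo-3-pentyl-1H-isochromen-8-yl)oxy]-2-pentylbenzoic acid | CCCCCc1cc2cc(O)cc(Oc3c(O)cc(O)c(C(=O)O)c3CCCCC)c2c(=O)o1 | target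

**Step count.** Total: 13 steps. Longest linear sequence: 13 steps (1 to 20).

**Steps most likely to fail**

Step 9 (key step). The base may hold the substrate as the stabilised enolate of the C6/C4a diketone, so that the C7 dienolate is hardly populated. Slow closure would then leave time for retro-oxa-Michael loss of the ring B aryloxide. The fallback sets out from 9 and comes back at 14. It replaces the diketone by an ynone of the same oxidation level that has no acidic C5 methylene and needs no dehydration. But-2-ynoic acid would be coupled with MeNHOMe·HCl and a carbodiimide to N-methoxy-N-methylbut-2-ynamide F1. The lithium dienolate of 9 (LiN(i-Pr)2, THF, −78 °C) would be acylated with it and quenched cold with acid to give benzyl 4,6-bis(benzyloxy)-3-{[(2E)-1-(tert-butoxy)-1,5-dioxooct-2-en-6-yn-3-yl]oxy}-2-pentylbenzoate F2. Catalytic DBU in THF should then deprotonate C7 and bring about 6-endo-dig conjugate addition of C8a to the ynone terminus C4a. Tautomerisation of the resulting cyclohexadienone gives 14.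

Step 8. The second deprotonation may stay incomplete, or the dianion may react through C7 or C8a instead of its terminal carbon, so that acetylation gives mixtures. The fallback sets out from 9, bypasses 11 and comes back at 12. It brings in C6, C5, C4a and C4 in one acylation as a masked acetoacetyl unit. Commercial ethyl 2-(2-methyl-1,3-dioxolan-2-yl)acetate would be converted with MeNHOMe·HCl and i-PrMgCl (THF, −20 °C) into N-methoxy-N-methyl-2-(2-methyl-1,3-dioxolan-2-yl)acetamide F3. The lithium dienolate of 9 (LiN(i-Pr)2, 1.1 equiv, THF, −78 °C) would be acylated with it to benzyl 4,6-bis(benzyloxy)-3-{[(2E)-1-(tert-butoxy)-6-(2-methyl-1,3-dioxolan-2-yl)-1,5-dioxohex-2-en-3-yl]oxy}-2-pentylbenzoate F4. Mild deketalisation (pyridinium p-toluenesulfonate, acetone/H2O, 45 °C) should leave the tert-butyl ester and the aryl enol ether intact and give 12.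

Step 11. Proton transfer from the enolisable amide to the benzylic anion, or self-condensation of the toluate, may outrun C-acylation. The fallback sets out from 15 and comes back at 17. It replaces the acylation by addition to an aldehyde followed by oxidation. The benzylic anion of 15 (LiN(i-Pr)2, THF, −78 °C) would be trapped with hexanal, which adds much faster than it is enolised. Cold quenching, before the alkoxide can lactonise, gives racemic benzyl 4,6-bis(benzyloxy)-3-[5-(benzyloxy)-2-(tert-butoxycarbonyl)-3-(2-hydroxyheptyl)phenoxy]-2-pentylbenzoate F5. Dess–Martin periodinane in CH2Cl2 would oxidise the secondary alcohol, removing its stereocentre, to ketone 17.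

**Further compounds**

F1 | step 9 | N-methoxy-N-methylbut-2-ynamide | CC#CC(=O)N(C)OC
F2 | step 9 | benzyl 4,6-bis(benzyloxy)-3-{[(2E)-1-(tert-butoxy)-1,5-dioxooct-2-en-6-yn-3-yl]oxy}-2-pentylbenzoate | CC(C)(C)OC(=O)/C=C(/Oc1c(OCc2ccccc2)cc(OCc2ccccc2)c(C(=O)OCc2ccccc2)c1CCCCC)CC(=O)C#CC
F3 | step 8 | N-methoxy-N-methyl-2-(2-methyl-1,3-dioxolan-2-yl)acetamide | CON(C)C(=O)CC1(C)OCCO1
F4 | step 8 | benzyl 4,6-bis(benzyloxy)-3-{[(2E)-1-(tert-butoxy)-6-(2-methyl-1,3-dioxolan-2-yl)-1,5-dioxohex-2-en-3-yl]oxy}-2-pentylbenzoate | CC(C)(C)OC(=O)/C=C(/Oc1c(OCc2ccccc2)cc(OCc2ccccc2)c(C(=O)OCc2ccccc2)c1CCCCC)CC(=O)CC1(C)OCCO1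
F5 | step 11 | benzyl 4,6-bis(benzyloxy)-3-[5-(benzyloxy)-2-(tert-butoxycarbonyl)-3-(2-hydroxyheptyl)phenoxy]-2-pentylbenzoate (racemic) | CCCCCC(O)Cc1cc(OCc2ccccc2)cc(Oc2c(OCc3ccccc3)cc(OCc3ccccc3)c(C(=O)OCc3ccccc3)c2CCCCC)c1C(=O)OC(C)(C)C
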